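A single forward rate constant cannot hold in oak if each Z costs one L.

| flask | G | L | Q | remark | time |
|---|---|---|---|---|---|
| birch | 0.38 M | 1.1 equiv | 0.057 M | run made earlier |  |
| oak | 1.1 M | 1.1 equiv | 0.057 M | run made earlier |  |
| violet | 0.57 M | 1.10 equiv | 0.0570 M |  | 6.0 min |
| grey | 0.57 M | 1.70 equiv | 0.0570 M |  | 6.0 min |
| ochre | 0.57 M | 2.50 equiv | 0.0570 M |  | 6.0 min |

| run | time / min | G / % | Z / % |
|---|---|---|---|
| birch | 0.250 | 82.6 | 5.4 |
| birch | 0.500 | 76.8 | 8.5 |
| birch | 1.00 | 68.8 | 15.6 |
| birch | 2.00 | 60.4 | 25.2 |
| birch | 4.00 | 49.3 | 35.6 |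
| oak | 0.667 | 68.8 | 26.2 |
| oak | 1.33 | 56.6 | 37.5 |
| oak | 2.00 | 51.2 | 43.7 |
| oak | 3.00 | 46.0 | 49.0 |
| oak | 4.00 | 43.4 | 50.9 |

(scatter of a reading: 0.3 percentage points)

* part of the G that has reacted at the end, violet
* part of the G that has reacted at the end, grey
* part of the G that has reacted at the end, ochre
* what raising the equivalents of L from its lowest to its highest value here does to the part of the G that has reacted (changes below 5 percentage points count as none) (it rises / it falls / no change)

- reactions considered so far: G + L <-> X + Z; L + X <-> J; G + Q -> D

The steps considered are G + L <-> X + Z, L + X <-> J and G + Q -> D.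

*Where does G go besides Z?* At 4.00 min in oak, 5.70% of the charge is in neither G nor Z, beside 5.18% for [Q]/[G]; birch reads 15.1% beside 15.0%. So I book [Q] as D, which is 10.0% of G in the new flasks, and 0.513 M of G remains for L.

*Why not one L per Z?* Oak makes Z at 0.187 M/min early and 0.0209 M/min late. Divided by mean [G][L], with one L per Z, that gives 0.316 /M/min falling to 0.0643 /M/min, so on this count the forward constant does not stay constant.

*Go round again.* Put the answer back: L + X -> J may take a second L. The two-L constant, a second-order rate constant with [L] reckoned as the charge less two L for each Z, reads 0.534 /M/min early and 0.383 /M/min late.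

*It still falls.* Yes, but the late figure rests on a difference of 1.9 percentage points between readings good to 0.3 points, so I carry the early one.

*Your numbers?* With z = [Z], a the G left for L and h half the L charge, ln[(h−z)a/((a−z)h)] = 2k(h−a)t. My reckoning gives 57.8% for violet, 76.5% for grey and 91.2% for ochre.

The forecast says 60%, 72% and 83% for the part of G reacted, and of that part with more L, it rises, on the grounds “Estimated Z at 6 min, close to equilibrium”. Mine stands lower for violet and higher for grey and ochre.

The flasks give 58.3%, 77.2% and 91.8%; from violet to ochre the part of G reacted behaves so: it rises, by 33 points.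

    G + L ⇌ X + Z (K = 3.77, k = 0.00926 /M/s)
    L + X ⇌ J, settled at all times (K = 2720 /M)
    G + Q → D (k = 0.378 /M/s)

The carried 0.534 /M/min had given 91.2% for ochre. A neighbour of ochre, charged with 0.620 equiv of L and otherwise held, reckons with the same constant to 38.5%, and it gives 38.8%. At 6.00 min that neighbour holds Z at 28.8% of the G charged, with 7.6% of its L left unbound.

All runs were generated by integration on assumed constants, noise included.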